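**Plan**

- Numbering (germacranolide): ring A is the furanone (C1 ketone, C2=C3, O bridging C3 and C10, C14 methyl on C10); ring C is the lactone (C6–O, C12, C11=C13, C7); C15 is the CH2OAc on C4; ring B is the nine-membered oxacycle C3–C4–C5–C6–C7–C8–C9–C10–O.
- Cuts, in retrosynthetic order: C8–O acyl; C7–C8; O–C3 of ring A (α'-hydroxy ynone); C3–C4 (Sonogashira); C7=C11 (RCM) and O6–C12 (ester); C5–C6 (alkynylation).
- Enabling feature: C8(OH)–C7–C11=C13 in ring C is a homoallylic alcohol, the retron of a carbonyl allylation. Ring B therefore opens to a 3-(bromomethyl)butenolide and a C8 aldehyde, two natively electrophilic carbons (C7, C8) joined by polarity reversal.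
- Forward order: ring C (butenolide, RCM), then ring A (gold cycloisomerisation), then ring B last by CrCl2-mediated intramolecular allylation, which also sets C7 and C8 and unveils the exocyclic methylene.
- Stereochemistry: C6 from asymmetric alkynylation of crotonaldehyde; C10 from (R)-citramalic acid; Z-C4=C5 from hydroxyl-directed trans-hydroalumination/iodination; C7 and C8 from the chair transition state of the ring closure, relayed from C6.
- Helpers: a methyl ketal ring ties up the C1 ketone and O8 until after the coupling; PMB on O15 and TBS on O13 are removed on the way.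

Key step: step 17

Assumption: in step 1 the (R,R)-ProPhenol/Me2Zn catalyst is taken to deliver the (S)-carbinol; if the sense is the opposite, (S,S)-ProPhenol is used and nothing else changes.

Note on descriptors: the C6 descriptor changes from S (compounds 3–11) to R (18 onward), and the C4=C5 descriptor from Z (iodides) to E (enynes) to Z (furanones), only through CIP priority changes; the geometry is the same throughout.

**Route**

Step 1
Reactants: 1 (2E)-but-2-enal; 2 4-methoxybenzyl propargyl ether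
Product: 3 (2E,4S)-7-[(4-methoxybenzyl)oxy]hept-2-en-5-yn-4-ol
Conditions: (R,R)-ProPhenol (10 mol%), Ph3PO (20 mol%), Me2Zn (3 equiv), toluene, 0 °C
Reagents that add atoms: none
Why: Zinc–ProPhenol asymmetric alkynylation of an enal, in which the dinuclear zinc catalyst holds alkynylzinc and aldehyde and adds the alkyne to one carbonyl face, sets C6 (4S here, the future 6R).

Step 2
Reactants: 3 (2E,4S)-7-[(4-methoxybenzyl)oxy]hept-2-en-5-yn-4-ol
Product: 5 (2Z,4S,5E)-2-iodo-1-[(4-methoxybenzyl)oxy]hepta-2,5-dien-4-ol, via cyclic sodium alkenylalanate 4 (not isolated)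
Conditions: NaAlH2(OCH2CH2OMe)2, THF, 0 °C; EtOAc, then I2, THF, −78 °C
Reagents that add atoms: iodine, II
Why: Hydroxyl-directed trans-hydroalumination of the propargylic alcohol puts aluminium on the distal alkyne carbon (C4) in a five-membered alanate, and iodinolysis with retention gives the Z-vinyl iodide (I cis to C6) without touching the carbinol centre.

Step 3
Reactants: 6 ethyl 2-(hydroxymethyl)prop-2-enoate
Product: 7 ethyl 2-{[(tert-butyldimethylsilyl)oxy]methyl}prop-2-enoate
Conditions: TBSCl, imidazole, CH2Cl2, 0 °C to rt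
Reagents that add atoms: tert-butyldimethylsilyl chloride, CC(C)(C)[Si](C)(C)Cl
Why: Standard silylation of a primary allylic alcohol protects the future C13 oxygen.

Step 4
Reactants: 7 ethyl 2-{[(tert-butyldimethylsilyl)oxy]methyl}prop-2-enoate
Product: 8 2-{[(tert-butyldimethylsilyl)oxy]methyl}prop-2-enoic acid
Conditions: LiOH, THF/H2O, 0 °C to rt; then 1 M HCl to pH 4, 0 °C
Reagents that add atoms: lithium hydroxide, [Li+].[OH-]
Why: Saponification of the ethyl ester proceeds cold, and the primary silyl ether tolerates LiOH and a brief mildly acidic work-up.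

Step 5
Reactants: 5 (2Z,4S,5E)-2-iodo-1-[(4-methoxybenzyl)oxy]hepta-2,5-dien-4-ol; 8 2-{[(tert-butyldimethylsilyl)oxy]methyl}prop-2-enoic acid
Product: 9 (2Z,4S,5E)-2-iodo-1-[(4-methoxybenzyl)oxy]hepta-2,5-dien-4-yl 2-{[(tert-butyldimethylsilyl)oxy]methyl}prop-2-enoate
Conditions: DCC, DMAP (cat.), CH2Cl2, 0 °C to rt
Reagents that add atoms: none
Why: Steglich esterification acylates the bis-allylic secondary alcohol on oxygen under neutral conditions, so the C6–O bond is not ionised and the configuration is kept.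

Step 6
Reactants: 9 (2Z,4S,5E)-2-iodo-1-[(4-methoxybenzyl)oxy]hepta-2,5-dien-4-yl 2-{[(tert-butyldimethylsilyl)oxy]methyl}prop-2-enoate
Product: 10 (5S)-3-{[(tert-butyldimethylsilyl)oxy]methyl}-5-{(1Z)-2-iodo-3-[(4-methoxybenzyl)oxy]prop-1-en-1-yl}furan-2(5H)-one
Conditions: second-generation Grubbs catalyst RuCl2(=CHPh)(H2IMes)(PCy3) (5 mol%), toluene, 80 °C
Reagents that add atoms: none
Why: Ring-closing metathesis between the propenyl group and the 2-substituted acrylate closes the butenolide (ring C) with loss of propene, and the hindered trisubstituted iodoalkene does not take part.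

Step 7
Reactants: 10 (5S)-3-{[(tert-butyldimethylsilyl)oxy]methyl}-5-{(1Z)-2-iodo-3-[(4-methoxybenzyl)oxy]prop-1-en-1-yl}furan-2(5H)-one
Product: 11 (5S)-3-{[(tert-butyldimethylsilyl)oxy]methyl}-5-[(1Z)-3-hydroxy-2-iodoprop-1-en-1-yl]furan-2(5H)-one
Conditions: DDQ, CH2Cl2/pH 7 buffer, 0 °C to rt
Reagents that add atoms: none
Why: Oxidative cleavage of the PMB ether by DDQ is neutral and leaves the silyl ether, the vinyl iodide and the base-sensitive butenolide untouched.

Step 8
Reactants: 12 (R)-citramalic acid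
Product: 13 2-[(4R)-2,2,4-trimethyl-5-oxo-1,3-dioxolan-4-yl]acetic acid
Conditions: 2,2-dimethoxypropane, TsOH·H2O (cat.), rt
Reagents that add atoms: 2,2-dimethoxypropane, COC(C)(C)OC
Why: Acetonide formation across the α-hydroxy acid gives the five-membered dioxolanone and thereby differentiates the two carboxyl groups; the quaternary centre (future C10) comes unchanged from the chiral pool.

Step 9
Reactants: 13 2-[(4R)-2,2,4-trimethyl-5-oxo-1,3-dioxolan-4-yl]acetic acid
Product: 15 (3R)-3-hydroxy-3-methyloxolan-2-one, via dioxolanone alcohol 14 (not isolated)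
Conditions: BH3·SMe2, THF, 0 °C to rt; MeOH; then TsOH·H2O (cat.), CH2Cl2, rt
Reagents that add atoms: none
Why: Borane reduces the free carboxylic acid chemoselectively beside the dioxolanone, and acid-catalysed translactonisation of the resulting alcohol expels acetone to give the γ-lactone without involving the quaternary centre.

Step 10
Reactants: 15 (3R)-3-hydroxy-3-methyloxolan-2-one
Product: 17 (3R)-2-ethynyl-2-methoxy-3-methyloxolan-3-ol, via ethynyl lactol 16 (not isolated)
Conditions: HC≡CMgBr (2.5 equiv), THF, −40 to 0 °C; then MsOH, MeOH, 0 °C to rt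
Reagents that add atoms: ethynylmagnesium bromide, C#C[Mg]Br; methanol, CO
Why: The acetylide adds once to the lactone because the chelated magnesium hemiketalate does not collapse in the cold, and acidic methanol turns the lactol into its methyl ketal (lactone-to-alkynyl-ketal sequence known from C-glycoside work), a temporary ring that masks the C1 ketone and O8.

Step 11
Reactants: 11 (5S)-3-{[(tert-butyldimethylsilyl)oxy]methyl}-5-[(1Z)-3-hydroxy-2-iodoprop-1-en-1-yl]furan-2(5H)-one; 17 (3R)-2-ethynyl-2-methoxy-3-methyloxolan-3-ol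
Product: 18 (5R)-3-{[(tert-butyldimethylsilyl)oxy]methyl}-5-{(1E)-2-(hydroxymethyl)-4-[(3R)-3-hydroxy-2-methoxy-3-methyloxolan-2-yl]but-1-en-3-yn-1-yl}furan-2(5H)-one
Conditions: PdCl2(PPh3)2 (5 mol%), CuI (10 mol%), iPr2NEt, THF, rt
Reagents that add atoms: none
Why: Sonogashira coupling forms C3–C4 with retention of the iodoalkene geometry (C3 ends cis to C6); a hindered tertiary amine at room temperature is chosen so that the γ-proton at C6 of the butenolide is not removed.

Step 12
Reactants: 18 enyne diol (as named in step 11)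
Product: 19 (2E)-3-[(2R)-4-{[(tert-butyldimethylsilyl)oxy]methyl}-5-oxo-2,5-dihydrofuran-2-yl]-2-{[(3R)-3-hydroxy-2-methoxy-3-methyloxolan-2-yl]ethynyl}prop-2-en-1-yl acetate
Conditions: Ac2O, pyridine, CH2Cl2, 0 °C
Reagents that add atoms: acetic anhydride, CC(=O)OC(C)=O
Why: Acetylation is selective for the primary allylic O15 hydroxyl because the tertiary C10 hydroxyl is too hindered to react at 0 °C; installing the acetate only now keeps an allylic acetate away from the palladium step.

Step 13
Reactants: 19 silyl ether acetate (as named in step 12)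
Product: 20 (2E)-3-[(2R)-4-(hydroxymethyl)-5-oxo-2,5-dihydrofuran-2-yl]-2-{[(3R)-3-hydroxy-2-methoxy-3-methyloxolan-2-yl]ethynyl}prop-2-en-1-yl acetate
Conditions: HF·pyridine, pyridine, THF, 0 °C to rt
Reagents that add atoms: none
Why: Buffered anhydrous fluoride cleaves the primary silyl ether without hydrolysing the ketal or the acetate and without enolising the butenolide.

Step 14
Reactants: 20 allylic alcohol (as named in step 13)
Product: 21 (2E)-3-[(2R)-4-(bromomethyl)-5-oxo-2,5-dihydrofuran-2-yl]-2-{[(3R)-3-hydroxy-2-methoxy-3-methyloxolan-2-yl]ethynyl}prop-2-en-1-yl acetate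
Conditions: CBr4, PPh3, 2,6-lutidine, CH2Cl2, −20 to 0 °C
Reagents that add atoms: tetrabromomethane, BrC(Br)(Br)Br
Why: Appel bromination converts only the primary allylic alcohol (the tertiary alcohol is inert) under neutral conditions, and the aldehyde that would react with this reagent is still masked in the ketal.

Step 15
Reactants: 21 bromomethyl butenolide ketal (as named in step 14)
Product: 23 (2Z)-3-[(2R)-4-(bromomethyl)-5-oxo-2,5-dihydrofuran-2-yl]-2-[(5R)-5-(2-hydroxyethyl)-5-methyl-4-oxo-4,5-dihydrofuran-2-yl]prop-2-en-1-yl acetate, via hydroxy ynone 22 (not isolated)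
Conditions: TsOH·H2O (10 mol%), acetone/H2O 10:1, rt; then AuCl3 (5 mol%), same flask, rt
Reagents that add atoms: water, O
Why: Acid hydrolysis of the methyl ketal releases the α'-hydroxy ynone, and gold π-activation of the alkyne triggers 5-endo-dig attack of the tertiary C10 hydroxyl on C3 (hydroxy ynone to 3(2H)-furanone cycloisomerisation), closing ring A with the C10 configuration intact and freeing O8.

Step 16
Reactants: 23 furanone alcohol (as named in step 15)
Product: 24 (2Z)-3-[(2R)-4-(bromomethyl)-5-oxo-2,5-dihydrofuran-2-yl]-2-[(5R)-5-methyl-4-oxo-5-(2-oxoethyl)-4,5-dihydrofuran-2-yl]prop-2-en-1-yl acetate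
Conditions: DMP, CH2Cl2, 0 °C to rt
Reagents that add atoms: none
Why: Dess–Martin oxidation gives the C8 aldehyde under neutral conditions that spare the allylic bromide and avoid base-induced β-elimination of the furanone oxygen.

Step 17
Reactants: 24 bromo aldehyde (as named in step 16)
Product: 26 [(2Z,4R,8R,9S,11R)-9-hydroxy-11-methyl-7-methylidene-6,12-dioxo-5,14-dioxatricyclo[9.2.1.0(4,8)]tetradeca-1(13),2-dien-2-yl]methyl acetate, via allylchromium dichloride 25 (not isolated)
Conditions: CrCl2 (8 equiv), THF, rt, 24 added by syringe pump over 10 h to about 2 mM; then H2O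
Reagents that add atoms: none
Why: Two equivalents of CrCl2 (divalent chromium) reduce the allylic C13–Br bond to the primary allylchromium species 25 (trivalent chromium), which adds to the tethered C8 aldehyde with allylic transposition through a six-membered chair transition state, so that C7–C8 forms and the ring C7=C11 bond moves to the exocyclic C11=C13 position. The closest known reaction type is the intramolecular Nozaki–Hiyama allylation of ω-formyl 2-(bromomethyl)acrylates and 3-(bromomethyl)butenolides used to close medium-ring α-methylene lactones. Ring B (the nine-membered oxacycle, equally the ten-membered carbocycle through C1–C2) closes in the exo-trig mode at the aldehyde, helped by the planar furanone and the Z-C4=C5 bond, which fix five ring atoms and hold both termini on one side. C7 is set by attack on the butenolide face anti to the C5 substituent at C6 (trans-fused lactone, 7R), and C8 by the ring-locked E-type allyl geometry (C6 trans to CH2Cr) with C9 equatorial in the chair, which gives the 7,8-anti relationship (8S). The step needs ring closure to beat intermolecular coupling and protonation (slow addition, high dilution), aldehyde over ketone selectivity (the allylchromium reagent ignores the vinylogous-ester ketone C1 and the acetate), γ- over α-attack (inherent to the primary allylchromium), and no lactone migration to O8 (the chromium alkoxide is kinetically inert).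

Step 18
Reactants: 26 macrocyclic alcohol (as named in step 17)
Product: 27 [(2Z,4R,8R,9S,11R)-2-(acetyloxymethyl)-11-methyl-7-methylidene-6,12-dioxo-5,14-dioxatricyclo[9.2.1.0(4,8)]tetradeca-1(13),2-dien-9-yl] 2-methylprop-2-enoate
Conditions: methacrylic anhydride, Et3N, DMAP (cat.), CH2Cl2, 0 °C
Reagents that add atoms: methacrylic anhydride, C=C(C)C(=O)OC(=O)C(C)=C
Why: DMAP-catalysed acylation of the secondary C8 alcohol occurs at oxygen with retention, and the cold, short reaction limits translactonisation and amine addition to the α-methylene lactone.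

**Compound list**

1 | (2E)-but-2-enal (crotonaldehyde) | C/C=C/C=O | starting material
2 | 1-methoxy-4-[(prop-2-yn-1-yloxy)methyl]benzene | C#CCOCc1ccc(OC)cc1 | starting material
3 | (2E,4S)-7-[(4-methoxybenzyl)oxy]hept-2-en-5-yn-4-ol | COc1ccc(COCC#C[C@H](/C=C/C)O)cc1 | intermediate
4 | cyclic sodium alkenylalanate (five-membered O–Al–C4=C5–C6 ring, two 2-methoxyethoxy groups on Al) | COCCO[Al-]1(OCCOC)O[C@@H](/C=C/C)C=C1COCc1ccc(OC)cc1.[Na+] | intermediate
5 | (2Z,4S,5E)-2-iodo-1-[(4-methoxybenzyl)oxy]hepta-2,5-dien-4-ol | COc1ccc(COC/C(I)=C/[C@H](/C=C/C)O)cc1 | intermediate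
6 | ethyl 2-(hydroxymethyl)prop-2-enoate | C=C(CO)C(=O)OCC | starting material
7 | ethyl 2-{[(tert-butyldimethylsilyl)oxy]methyl}prop-2-enoate | C=C(CO[Si](C)(C)C(C)(C)C)C(=O)OCC | intermediate
8 | 2-{[(tert-butyldimethylsilyl)oxy]methyl}prop-2-enoic acid | C=C(CO[Si](C)(C)C(C)(C)C)C(=O)O | intermediate
9 | (2Z,4S,5E)-2-iodo-1-[(4-methoxybenzyl)oxy]hepta-2,5-dien-4-yl 2-{[(tert-butyldimethylsilyl)oxy]methyl}prop-2-enoate | COc1ccc(COC/C(I)=C/[C@H](/C=C/C)OC(=O)C(=C)CO[Si](C)(C)C(C)(C)C)cc1 | intermediate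
10 | (5S)-3-{[(tert-butyldimethylsilyl)oxy]methyl}-5-{(1Z)-2-iodo-3-[(4-methoxybenzyl)oxy]prop-1-en-1-yl}furan-2(5H)-one | COc1ccc(COC/C(I)=C/[C@H]2OC(=O)C(CO[Si](C)(C)C(C)(C)C)=C2)cc1 | intermediate
11 | (5S)-3-{[(tert-butyldimethylsilyl)oxy]methyl}-5-[(1Z)-3-hydroxy-2-iodoprop-1-en-1-yl]furan-2(5H)-one | OC/C(I)=C/[C@H]1OC(=O)C(CO[Si](C)(C)C(C)(C)C)=C1 | intermediate
12 | (R)-citramalic acid, (2R)-2-hydroxy-2-methylbutanedioic acid | OC(=O)C[C@@](C(=O)O)(C)O | starting material
13 | 2-[(4R)-2,2,4-trimethyl-5-oxo-1,3-dioxolan-4-yl]acetic acid | OC(=O)C[C@@]1(C)OC(C)(C)OC1=O | intermediate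
14 | (5R)-5-(2-hydroxyethyl)-2,2,5-trimethyl-1,3-dioxolan-4-one | OCC[C@@]1(C)OC(C)(C)OC1=O | intermediate
15 | (3R)-3-hydroxy-3-methyloxolan-2-one | O=C1OCC[C@@]1(C)O | intermediate
16 | (3R)-2-ethynyl-3-methyloxolane-2,3-diol (anomer mixture) | C#CC1(O)OCC[C@@]1(C)O | intermediate
17 | (3R)-2-ethynyl-2-methoxy-3-methyloxolan-3-ol (mixture at C2) | C#CC1(OC)OCC[C@@]1(C)O | intermediate
18 | (5R)-3-{[(tert-butyldimethylsilyl)oxy]methyl}-5-{(1E)-2-(hydroxymethyl)-4-[(3R)-3-hydroxy-2-methoxy-3-methyloxolan-2-yl]but-1-en-3-yn-1-yl}furan-2(5H)-one | COC1(C#C/C(CO)=C\[C@H]2OC(=O)C(CO[Si](C)(C)C(C)(C)C)=C2)OCC[C@@]1(C)O | intermediate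
19 | (2E)-3-[(2R)-4-{[(tert-butyldimethylsilyl)oxy]methyl}-5-oxo-2,5-dihydrofuran-2-yl]-2-{[(3R)-3-hydroxy-2-methoxy-3-methyloxolan-2-yl]ethynyl}prop-2-en-1-yl acetate | COC1(C#C/C(COC(C)=O)=C\[C@H]2OC(=O)C(CO[Si](C)(C)C(C)(C)C)=C2)OCC[C@@]1(C)O | intermediate
20 | (2E)-3-[(2R)-4-(hydroxymethyl)-5-oxo-2,5-dihydrofuran-2-yl]-2-{[(3R)-3-hydroxy-2-methoxy-3-methyloxolan-2-yl]ethynyl}prop-2-en-1-yl acetate | COC1(C#C/C(COC(C)=O)=C\[C@H]2OC(=O)C(CO)=C2)OCC[C@@]1(C)O | intermediate
21 | (2E)-3-[(2R)-4-(bromomethyl)-5-oxo-2,5-dihydrofuran-2-yl]-2-{[(3R)-3-hydroxy-2-methoxy-3-methyloxolan-2-yl]ethynyl}prop-2-en-1-yl acetate | COC1(C#C/C(COC(C)=O)=C\[C@H]2OC(=O)C(CBr)=C2)OCC[C@@]1(C)O | intermediate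
22 | (2E,6R)-2-{[(2R)-4-(bromomethyl)-5-oxo-2,5-dihydrofuran-2-yl]methylidene}-6,8-dihydroxy-6-methyl-5-oxooct-3-yn-1-yl acetate (in equilibrium with its cyclic hemiketal) | OCC[C@@](C)(O)C(=O)C#C/C(COC(C)=O)=C\[C@H]1OC(=O)C(CBr)=C1 | intermediate
23 | (2Z)-3-[(2R)-4-(bromomethyl)-5-oxo-2,5-dihydrofuran-2-yl]-2-[(5R)-5-(2-hydroxyethyl)-5-methyl-4-oxo-4,5-dihydrofuran-2-yl]prop-2-en-1-yl acetate | OCC[C@@]1(C)OC(=CC1=O)/C(COC(C)=O)=C\[C@H]1OC(=O)C(CBr)=C1 | intermediate
24 | (2Z)-3-[(2R)-4-(bromomethyl)-5-oxo-2,5-dihydrofuran-2-yl]-2-[(5R)-5-methyl-4-oxo-5-(2-oxoethyl)-4,5-dihydrofuran-2-yl]prop-2-en-1-yl acetate | O=CC[C@@]1(C)OC(=CC1=O)/C(COC(C)=O)=C\[C@H]1OC(=O)C(CBr)=C1 | intermediate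
25 | allylchromium dichloride derived from 24 (CrCl2 on C13) | O=CC[C@@]1(C)OC(=CC1=O)/C(COC(C)=O)=C\[C@H]1OC(=O)C(C[Cr](Cl)Cl)=C1 | intermediate
26 | [(2Z,4R,8R,9S,11R)-9-hydroxy-11-methyl-7-methylidene-6,12-dioxo-5,14-dioxatricyclo[9.2.1.0(4,8)]tetradeca-1(13),2-dien-2-yl]methyl acetate | O[C@H]1C[C@@]2(C)OC(=CC2=O)/C(COC(C)=O)=C\[C@H]2OC(=O)C(=C)[C@H]12 | intermediate
27 | [(2Z,4R,8R,9S,11R)-2-(acetyloxymethyl)-11-methyl-7-methylidene-6,12-dioxo-5,14-dioxatricyclo[9.2.1.0(4,8)]tetradeca-1(13),2-dien-9-yl] 2-methylprop-2-enoate (15-O-acetylgoyazensolide) | C=C(C)C(=O)O[C@H]1C[C@@]2(C)OC(=CC2=O)/C(COC(C)=O)=C\[C@H]2OC(=O)C(=C)[C@H]12 | target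

**Count**

Total steps: 18. Longest linear sequence: 13 steps (1, 2, 5, 6, 7, 11 to 18).

**Steps most likely to fail**

1. Step 17. The tether may force the aldehyde chain axial in the chair, so that the ring closes through the diastereomeric transition state and C8 is mis-set; slow closure also lets protonation and dimerisation of the allylchromium compete. Fallback: setting out from 24, the C8-epimeric macrocyclic alcohol F1 is taken on instead of 26 and esterified with inversion under Mitsunobu conditions (methacrylic acid, PPh3, DIAD, toluene, 0 °C). This gives 27 directly and bypasses step 18.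

2. Step 11. The amine may deprotonate the γ-position of the butenolide (C6–H, allylic and vinylogously acidic), which would erode the C6 configuration during the coupling. Fallback: setting out from 17, double deprotonation (n-BuLi, THF, −78 °C) and C-stannylation with Bu3SnCl give the alkynylstannane F2. This is joined to 11 by a base-free Stille coupling (Pd2(dba)3, AsPh3, DMF, rt), returning to 18.

3. Step 15. The allylic bromide may be lost by solvolysis, or the ketal may hydrolyse incompletely, under the aqueous acid/gold conditions. Fallback: the bromide is postponed. Setting out from 19, PPTS in aqueous acetone gives the silyl-protected hydroxy ynone F3, which (Ph3P)AuNTf2 in CH2Cl2 cycloisomerises to the silyl-protected furanone alcohol F4. DMP then gives the silyl-protected aldehyde F5, and HF·pyridine frees the hydroxy aldehyde F6. Corey–Kim bromination (NBS, Me2S, CH2Cl2, −20 °C), which converts the allylic alcohol and leaves the aldehyde alone, returns to 24.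

**Further compounds**

F1 | step 17 | [(2Z,4R,8R,9R,11R)-9-hydroxy-11-methyl-7-methylidene-6,12-dioxo-5,14-dioxatricyclo[9.2.1.0(4,8)]tetradeca-1(13),2-dien-2-yl]methyl acetate (C8 epimer of 26) | O[C@@H]1C[C@@]2(C)OC(=CC2=O)/C(COC(C)=O)=C\[C@H]2OC(=O)C(=C)[C@H]12
F2 | step 11 | (3R)-2-methoxy-3-methyl-2-[(tributylstannyl)ethynyl]oxolan-3-ol | CCCC[Sn](CCCC)(CCCC)C#CC1(OC)OCC[C@@]1(C)O
F3 | step 15 | (2E,6R)-2-{[(2R)-4-{[(tert-butyldimethylsilyl)oxy]methyl}-5-oxo-2,5-dihydrofuran-2-yl]methylidene}-6,8-dihydroxy-6-methyl-5-oxooct-3-yn-1-yl acetate | OCC[C@@](C)(O)C(=O)C#C/C(COC(C)=O)=C\[C@H]1OC(=O)C(CO[Si](C)(C)C(C)(C)C)=C1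
F4 | step 15 | (2Z)-3-[(2R)-4-{[(tert-butyldimethylsilyl)oxy]methyl}-5-oxo-2,5-dihydrofuran-2-yl]-2-[(5R)-5-(2-hydroxyethyl)-5-methyl-4-oxo-4,5-dihydrofuran-2-yl]prop-2-en-1-yl acetate | OCC[C@@]1(C)OC(=CC1=O)/C(COC(C)=O)=C\[C@H]1OC(=O)C(CO[Si](C)(C)C(C)(C)C)=C1
F5 | step 15 | (2Z)-3-[(2R)-4-{[(tert-butyldimethylsilyl)oxy]methyl}-5-oxo-2,5-dihydrofuran-2-yl]-2-[(5R)-5-methyl-4-oxo-5-(2-oxoethyl)-4,5-dihydrofuran-2-yl]prop-2-en-1-yl acetate | O=CC[C@@]1(C)OC(=CC1=O)/C(COC(C)=O)=C\[C@H]1OC(=O)C(CO[Si](C)(C)C(C)(C)C)=C1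
F6 | step 15 | (2Z)-3-[(2R)-4-(hydroxymethyl)-5-oxo-2,5-dihydrofuran-2-yl]-2-[(5R)-5-methyl-4-oxo-5-(2-oxoethyl)-4,5-dihydrofuran-2-yl]prop-2-en-1-yl acetate | O=CC[C@@]1(C)OC(=CC1=O)/C(COC(C)=O)=C\[C@H]1OC(=O)C(CO)=C1
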